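**Plan**

- Retrosynthesis: the bond between the linker CH2 and C-4 of the cyclohexadienone core is cut first (reductive Knoevenagel transform). This separates a cyclopentane β-hydroxy aldehyde from the (6R)-acyl trione core, which is in turn cut between its quaternary carbon and the prenyl group (allylic dearomatisation of a C-methylated acylphloroglucinol).
- Enabling feature of the cyclopentane: with the linker carbon at the acyl oxidation level, isopropenyl sits on the ring carbon β to it (C-5) and the methyl carbinol carbon (C-2) is bonded to its α-carbon (C-1). Ring bond C-1–C-2 and the C-5–isopropenyl bond are therefore the aldol and conjugate-addition bonds of an acyclic (E)-6-oxohept-2-enoyl imide.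
- Forward: N-acryloyl oxazolidinone, cross-metathesis with hex-5-en-2-one, then isopropenylcopper addition with in-flask aldol closure of the cyclopentane (the only ring made). Reductive release and oxidation give the aldehyde, which is joined in the last step to the six-membered core made separately in two steps.
- Stereochemistry: the benzyl oxazolidinone fixes the isopropenyl-bearing carbon. The cyclisation transition state (trans ring substituents, magnesium-bridged aldol) fixes the other two ring centres relative to it. A chiral palladium catalyst fixes the quaternary carbon of the core, and the final union creates no stereocentre.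

Key step: step 3

Assumption: the sense of induction of the Trost ligand with this phloroglucinolate cannot be predicted with confidence, so step 7 is written for whichever ligand enantiomer gives the (R) core, as judged from the first run; trione-core compounds are drawn in the dienol tautomer of the target SMILES.

**Route**

Step 1
Reactants: 1 4-benzyloxazolidin-2-one (enantiomer chosen for the 5R configuration of the cyclopentane in step 3); 2 acryloyl chloride
Product: 4 3-acryloyl-4-benzyloxazolidin-2-one, via N-bromomagnesium oxazolidinone 3 (not isolated)
Conditions: MeMgBr (1.05 equiv), THF, 0 °C; then 2 (1.2 equiv), −78 → 0 °C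
Reagents that add atoms: acryloyl chloride (2), C=CC(Cl)=O
Why: N-acylation of the magnesium amide of the oxazolidinone by the acid chloride (standard preparation of N-enoyl imides), the magnesium counter-ion being mild enough to limit anionic polymerisation of the acrylate; no stereocentre is formed and that of the auxiliary is not involved.

Step 2
Reactants: 4 3-acryloyl-4-benzyloxazolidin-2-one; 5 hex-5-en-2-one
Product: 6 4-benzyl-3-[(E)-6-oxohept-2-enoyl]oxazolidin-2-one
Conditions: second-generation Grubbs catalyst RuCl2(=CHPh)(PCy3)(H2IMes) (5 mol %), 5 (3 equiv), CH2Cl2, 40 °C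
Reagents that add atoms: hex-5-en-2-one (5), CC(=O)CCC=C
Why: Olefin cross-metathesis between the electron-poor N-acryloyl imide and an excess of the unhindered terminal alkene, a pairing that favours the cross product and, being reversible, should deliver the (E)-enoyl imide while ethene escapes and drives the reaction.

Step 3
Reactants: 6 4-benzyl-3-[(E)-6-oxohept-2-enoyl]oxazolidin-2-one; 7 isopropenylmagnesium bromide
Product: 10 4-benzyl-3-[(1S,2R,5R)-2-hydroxy-2-methyl-5-(prop-1-en-2-yl)cyclopentane-1-carbonyl]oxazolidin-2-one, via bromomagnesium Z-enolate 8 (not isolated), via bromomagnesium aldolate 9 (not isolated)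
Conditions: 7 (1.5 equiv), CuBr·SMe2 (1.5 equiv), THF/Me2S, −40 °C; then 6, −40 → 0 °C; sat. aq. NH4Cl at 0 °C
Reagents that add atoms: isopropenylmagnesium bromide (7), C=C(C)[Mg]Br
Why: Transmetalation of 7 with CuBr·SMe2 gives isopropenylcopper and MgBr2; magnesium binds both imide carbonyls of 6, the copper reagent adds to the β-carbon of the s-cis enoyl unit, and the resulting chelated (Z)-enolate 8 attacks the methyl ketone on warming to give aldolate 9, which is protonated on work-up. The closest known reaction type is the organocopper conjugate addition to N-enoyl oxazolidinones run in tandem with an intramolecular aldol addition to a tethered ketone (Michael-initiated ring closure of ω-oxo enoates and enimides). The cyclopentane closes in a 5-exo-trig aldol of the enolexo kind, the enolate carbon bonding to the ketone carbon at the far end of the three-atom tether. The isopropenyl-bearing carbon (C-5, R) is set by the auxiliary, whose benzyl group covers one face of the chelated enoyl plane so that copper delivers the alkenyl group to the other; C-1 (S) follows from the cyclisation transition state, in which the isopropenyl group lies pseudo-equatorial and ends up trans to the acyl group, and C-2 (R) from the magnesium bridge between enolate oxygen and ketone oxygen, which puts the new hydroxyl cis to the acyl group and the methyl group trans. The step needs conjugate addition in preference to attack on the ketone and one enoyl face in preference to the other; both are secured by the two-point magnesium chelate of the imide, which activates only the enoyl unit towards the ketone-inert organocopper reagent and fixes the conformation that the benzyl group shields.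

Step 4
Reactants: 10 4-benzyl-3-[(1S,2R,5R)-2-hydroxy-2-methyl-5-(prop-1-en-2-yl)cyclopentane-1-carbonyl]oxazolidin-2-one
Product: 11 (1R,2R,3R)-2-(hydroxymethyl)-1-methyl-3-(prop-1-en-2-yl)cyclopentan-1-ol
Conditions: LiBH4 (2.5 equiv), MeOH (2.5 equiv), THF/Et2O, 0 °C; aqueous work-up
Reagents that add atoms: none
Why: Reductive cleavage of the N-acyl oxazolidinone by LiBH4, in which hydride attacks the exocyclic imide carbonyl (delivery being helped by the neighbouring cis hydroxyl as its alkoxyborohydride) and the aldehyde formed is reduced on to the primary alcohol while the auxiliary is released intact; the ring stereocentres and the alkene are untouched.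

Step 5
Reactants: 11 (1R,2R,3R)-2-(hydroxymethyl)-1-methyl-3-(prop-1-en-2-yl)cyclopentan-1-ol
Product: 12 (1S,2R,5R)-2-hydroxy-2-methyl-5-(prop-1-en-2-yl)cyclopentane-1-carbaldehyde
Conditions: TEMPO (10 mol %), PhI(OAc)2 (1.1 equiv), CH2Cl2, 0 °C → rt; short silica plug, used at once
Reagents that add atoms: none
Why: Oxoammonium (TEMPO/PhI(OAc)2) oxidation, which stops at the aldehyde for a primary alcohol and cannot oxidise the tertiary one; the formyl group already sits trans to both neighbouring carbon substituents, so the α-centre has no drive to epimerise, and the aldehyde is used at once to avoid dehydration.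

Step 6
Reactants: 13 2-methylbenzene-1,3,5-triol (2-methylphloroglucinol); 14 2-methylpropanoyl chloride
Product: 15 2-methyl-1-(2,4,6-trihydroxy-3-methylphenyl)propan-1-one
Conditions: AlCl3 (4 equiv), PhNO2, rt → 65 °C; then ice/aq. HCl
Reagents that add atoms: 2-methylpropanoyl chloride (14), CC(C)C(Cl)=O
Why: Friedel–Crafts acylation of the electron-rich triol, in which the two free ring positions of 13 are equivalent so that a single ketone results and the first acyl group deactivates the ring towards a second.

Step 7
Reactants: 15 2-methyl-1-(2,4,6-trihydroxy-3-methylphenyl)propan-1-one; 16 3-methylbut-2-en-1-yl acetate (prenyl acetate)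
Product: 17 (6R)-3,5-dihydroxy-6-methyl-6-(3-methylbut-2-en-1-yl)-2-(2-methylpropanoyl)cyclohexa-2,4-dien-1-one
Conditions: [Pd(C3H5)Cl]2 (2.5 mol %), DACH-phenyl Trost ligand (7.5 mol %; the enantiomer that gives 6R), 16 (1.0 equiv), Et3N (2 equiv), THF, 0 °C → rt; aq. HCl, product extracted into aq. NaHCO3 and re-acidified
Reagents that add atoms: 3-methylbut-2-en-1-yl acetate (16), CC(=O)OCC=C(C)C
Why: Asymmetric Tsuji–Trost allylic dearomatisation, in which the zerovalent palladium–ligand complex ionises 16 to a π-prenyl cation that the ammonium phloroglucinolate of 15 should attack at the unsubstituted allyl terminus through its methyl-bearing ring carbon (the more electron-rich nucleophilic carbon, whose alkylation gives the stabilised vinylogous-acid trione), while the chiral ligand pocket distinguishes the two ring faces (acyl-chelated hydroxyl on one flank, free phenolate on the other) and so sets the quaternary centre; the strongly acidic product is separated from any aromatic C-prenyl isomer by the bicarbonate extraction.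

Step 8
Reactants: 12 (1S,2R,5R)-2-hydroxy-2-methyl-5-(prop-1-en-2-yl)cyclopentane-1-carbaldehyde; 17 (6R)-3,5-dihydroxy-6-methyl-6-(3-methylbut-2-en-1-yl)-2-(2-methylpropanoyl)cyclohexa-2,4-dien-1-one
Product: 19 (6R)-3,5-dihydroxy-4-{[(1S,2R,5R)-2-hydroxy-2-methyl-5-(prop-1-en-2-yl)cyclopentyl]methyl}-6-methyl-6-(3-methylbut-2-en-1-yl)-2-(2-methylpropanoyl)cyclohexa-2,4-dien-1-one (target CNP0261875.1), via alkylidene trione 18 (not isolated)
Conditions: L-proline (20 mol %), Hantzsch ester (diethyl 2,6-dimethyl-1,4-dihydropyridine-3,5-dicarboxylate, 1.1 equiv), CH2Cl2, rt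
Reagents that add atoms: none
Why: Organocatalytic reductive alkylation, in which proline-mediated Knoevenagel condensation of the aldehyde with the only C–H position of the vinylogous acid (C-4, between the two enol carbons) gives alkylidene 18, whose electron-poor exocyclic double bond is reduced at once by hydride transfer from the Hantzsch ester, so that neither the isopropenyl nor the prenyl alkene is touched and no stereocentre is formed or disturbed.

**Compound list**

1 | 4-benzyloxazolidin-2-one (one enantiomer; the auxiliary is named and drawn without stereodescriptors throughout) | O=C1NC(Cc2ccccc2)CO1 | starting material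
2 | acryloyl chloride | C=CC(Cl)=O | starting material
3 | N-bromomagnesium salt of 4-benzyloxazolidin-2-one (formed in the flask) | O=C1N([Mg]Br)C(Cc2ccccc2)CO1 | intermediate
4 | 3-acryloyl-4-benzyloxazolidin-2-one | C=CC(=O)N1C(Cc2ccccc2)COC1=O | intermediate
5 | hex-5-en-2-one | CC(=O)CCC=C | starting material
6 | 4-benzyl-3-[(E)-6-oxohept-2-enoyl]oxazolidin-2-one | CC(=O)CC/C=C/C(=O)N1C(Cc2ccccc2)COC1=O | intermediate
7 | isopropenylmagnesium bromide (commercial THF solution) | C=C(C)[Mg]Br | starting material
8 | bromomagnesium (Z)-enolate of 4-benzyl-3-[(3R)-6-oxo-3-(prop-1-en-2-yl)heptanoyl]oxazolidin-2-one (formed in the flask) | C=C(C)[C@H](CCC(C)=O)/C=C(\O[Mg]Br)N1C(Cc2ccccc2)COC1=O | intermediate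
9 | bromomagnesium alkoxide (aldolate) of 10 (formed in the flask) | C=C(C)[C@@H]1CC[C@@](C)(O[Mg]Br)[C@H]1C(=O)N1C(Cc2ccccc2)COC1=O | intermediate
10 | 4-benzyl-3-[(1S,2R,5R)-2-hydroxy-2-methyl-5-(prop-1-en-2-yl)cyclopentane-1-carbonyl]oxazolidin-2-one | C=C(C)[C@@H]1CC[C@@](C)(O)[C@H]1C(=O)N1C(Cc2ccccc2)COC1=O | intermediate
11 | (1R,2R,3R)-2-(hydroxymethyl)-1-methyl-3-(prop-1-en-2-yl)cyclopentan-1-ol | C=C(C)[C@@H]1CC[C@@](C)(O)[C@H]1CO | intermediate
12 | (1S,2R,5R)-2-hydroxy-2-methyl-5-(prop-1-en-2-yl)cyclopentane-1-carbaldehyde | C=C(C)[C@@H]1CC[C@@](C)(O)[C@H]1C=O | intermediate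
13 | 2-methylbenzene-1,3,5-triol (2-methylphloroglucinol) | Cc1c(O)cc(O)cc1O | starting material
14 | 2-methylpropanoyl chloride | CC(C)C(Cl)=O | starting material
15 | 2-methyl-1-(2,4,6-trihydroxy-3-methylphenyl)propan-1-one | CC(C)C(=O)c1c(O)cc(O)c(C)c1O | intermediate
16 | 3-methylbut-2-en-1-yl acetate (prenyl acetate) | CC(=O)OCC=C(C)C | starting material
17 | (6R)-3,5-dihydroxy-6-methyl-6-(3-methylbut-2-en-1-yl)-2-(2-methylpropanoyl)cyclohexa-2,4-dien-1-one | OC1=CC(O)=C(C(=O)C(C)C)C(=O)[C@]1(C)CC=C(C)C | intermediate
18 | alkylidene trione: derivative of 17 in which the former aldehyde carbon of 12 is doubly bonded to C-4 of the core, alkene geometry not defined (formed in the flask) | C=C(C)[C@@H]1CC[C@@](C)(O)[C@H]1C=C1C(=O)C(C(=O)C(C)C)=C(O)[C@](C)(CC=C(C)C)C1=O | intermediate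
19 | (6R)-3,5-dihydroxy-4-{[(1S,2R,5R)-2-hydroxy-2-methyl-5-(prop-1-en-2-yl)cyclopentyl]methyl}-6-methyl-6-(3-methylbut-2-en-1-yl)-2-(2-methylpropanoyl)cyclohexa-2,4-dien-1-one | C=C(C)[C@@H]1CC[C@@](C)(O)[C@H]1CC1=C(O)[C@@](C)(CC=C(C)C)C(=O)C(C(=O)C(C)C)=C1O | target

**Step count and risks**

Total step count: 8. Longest linear sequence: 6 steps (steps 1, 2, 3, 4, 5 and 8); the core arm (steps 6 and 7) joins at step 8.

Steps most likely to fail:

Step 7. The ligand pocket may differentiate the two faces of the flat phloroglucinolate poorly, leaving the core with low enantiomeric purity. Prenylation at the unsubstituted ring carbon, or a second prenylation of the product, may also drain material. Fallback: starting from 15, classical base-mediated dearomative alkylation (prenyl bromide, NaOMe, MeOH, 0 °C) should give the racemic core F1. Its enantiomers are separated by preparative chromatography on a chiral stationary phase (amylose carbamate phase, supercritical CO2/MeOH). The (R)-enantiomer is 17, where the route is rejoined.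

Step 3. The chelated magnesium enolate may be protonated on work-up before it has cyclised. The aldolate may attack the oxazolidinone carbonyl or revert by retro-aldol cleavage on warming, and facial control with an alkenylcopper reagent may be incomplete. Fallback: starting from 6, the same organocopper addition is run at −78 °C and quenched cold with acetic acid to isolate the open-chain keto imide F2. Soft enolisation of its imide (TiCl4, iPr2NEt, CH2Cl2, −78 °C) then effects the ring-closing aldol through the chlorotitanium enolate as a separate operation. This returns to the route at 10.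

Step 8. Under amine catalysis the β-hydroxy aldehyde may lose water to the conjugated cyclopentene aldehyde, or open by retro-aldol cleavage, faster than the hindered α-branched carbonyl condenses. Fallback: starting from 11, both hydroxyls are silylated (TESOTf, 2,6-lutidine, CH2Cl2) to the bis(triethylsilyl) ether F3. Swern oxidation converts a primary triethylsilyl ether directly into the aldehyde and leaves the tertiary one, giving the silyloxy aldehyde F4, which can no longer fragment. Coupling with 17 under the conditions of step 8 gives the target silyl ether F5, and buffered fluoride (TBAF, AcOH, THF) then releases 19, where the route is rejoined.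

Further compounds
F1 | step 7 | racemic 3,5-dihydroxy-6-methyl-6-(3-methylbut-2-en-1-yl)-2-(2-methylpropanoyl)cyclohexa-2,4-dien-1-one | OC1=CC(O)=C(C(=O)C(C)C)C(=O)C1(C)CC=C(C)C
F2 | step 3 | 4-benzyl-3-[(3R)-6-oxo-3-(prop-1-en-2-yl)heptanoyl]oxazolidin-2-one | C=C(C)[C@H](CCC(C)=O)CC(=O)N1C(Cc2ccccc2)COC1=O
F3 | step 8 | bis(triethylsilyl) ether of diol 11 | C=C(C)[C@@H]1CC[C@@](C)(O[Si](CC)(CC)CC)[C@H]1CO[Si](CC)(CC)CC
F4 | step 8 | (1S,2R,5R)-2-methyl-5-(prop-1-en-2-yl)-2-[(triethylsilyl)oxy]cyclopentane-1-carbaldehyde | C=C(C)[C@@H]1CC[C@@](C)(O[Si](CC)(CC)CC)[C@H]1C=O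
F5 | step 8 | triethylsilyl ether of 19 at the tertiary hydroxyl | C=C(C)[C@@H]1CC[C@@](C)(O[Si](CC)(CC)CC)[C@H]1CC1=C(O)[C@@](C)(CC=C(C)C)C(=O)C(C(=O)C(C)C)=C1O
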